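The pitfall in a dosed flask is to read a large share of starting material as slow chemistry: the percentages count the whole charge, and starting material keeps arriving while it is lost. Here starting material is dosed into a stirred solution holding protic impurity, and ring, open dimer and open trimer appear.

| setting | beta | delta | epsilon | flask |
|---|---|---|---|---|
| starting material | 0.028 M (fed, over 50 h) | 0.044 M (fed, over 50 h) | 0.020 M (fed, over 50 h) | 0.020 M (fed, over 50 h) |
| protic impurity | 2 mM | 2 mM | 1 mM | 2.00 mM |
| remark | run made earlier; the fed solution adds 1.0 times the starting volume | run made earlier; the fed solution adds 1.0 times the starting volume | run made earlier; the fed solution adds 1.0 times the starting volume | the fed solution adds 1.0 times the starting volume |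
| time |  |  |  | 2.0 d |

| run | time / h | ring / % | open dimer / % | starting material / % | open trimer / % |
|---|---|---|---|---|---|
| beta | 6.00 | 1.0 | 0 | 11.0 | 0 |
| beta | 15.0 | 2.7 | 1.6 | 25.2 | 0.2 |
| beta | 30.0 | 7.4 | 5.4 | 41.3 | 0.8 |
| beta | 50.0 | 19.4 | 14.9 | 56.2 | 3.6 |
| delta | 4.00 | 0 | 0.1 | 7.9 | 0 |
| delta | 8.00 | 0.6 | 0.6 | 14.1 | 0.3 |
| delta | 20.0 | 3.5 | 3.3 | 30.7 | 0 |
| delta | 50.0 | 18.2 | 19.2 | 51.3 | 7.5 |
| epsilon | 4.00 | 0.4 | 0 | 8.0 | 0.1 |
| epsilon | 8.00 | 0.6 | 0.4 | 15.0 | 0.5 |
| epsilon | 20.0 | 3.6 | 1.7 | 32.9 | 0 |
| epsilon | 50.0 | 20.6 | 12.8 | 61.1 | 2.2 |

(scatter of a reading: 0.3 percentage points)

- a species is counted by the starting material in it: one open dimer counts as two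
- a species is counted by the starting material in it: one open trimer counts as three
- charges are per starting volume, the dose included; the dosed solution carries all of it
- the numbers in the tables scatter with a standard deviation of 0.3 percentage points
- percentages count the whole charge, also what has not yet gone in

- the species that holds most of what was charged as starting material, at 2.0 d (open trimer / starting material / open dimer / ring)
- the largest share itself, whichever of these holds it, in percent of the starting material charged

I take ring to form from one molecule of starting material, so that its rate goes as c(starting material); open dimer counts two, so I take its rate to go as the square. Dividing one rate by the other removes time and leaves a ratio that grows with concentration. So at the end of each feed I divide the share in open dimer and open trimer by the share in ring, and that by the charge: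

epsilon 36.4 /M, beta 34.1 /M, delta 33.3 /M; mean 34.6 /M

The three readings stay close while the charge goes to twice its value, so I carry the mean as g, the chain ratio, a selectivity factor. For the flask it gives

R = g · c(starting material, charged) = 0.692

so I expect less in open dimer and open trimer together than in ring.

The beta balance falls short by 5.90%, less than the 7.14% its impurity could take one for one. So in the flask I subtract the impurity's whole 10.0% from the 96.0% fed, and take epsilon's ring, 20.6%, as a generous value:

low estimate = 96.0% − 10.0% − 20.6% · (1 + R) = 51.1%

I commit to starting material, near or above this estimate, which is more than epsilon's ring. The forecast, a different number from my estimate, says starting material at 58.3%: “Starting material stays the largest pool in every run”.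

The flask gives starting material at 57.7%, more than my low estimate and more than ring, open dimer or open trimer; its open dimer and open trimer over its ring come to 0.682, against my 0.692.

    starting material → ring (k = 0.0114 /h)
    2 starting material → open dimer (k = 0.732 /M/h)
    starting material + open dimer → open trimer (k = 1.39 /M/h)
    starting material + protic impurity → quenched substrate (k = 6.20 /M/h)

A neighbour flask charged with 0.080 M of starting material, its other charges and its time held, tests the chain ratio at a larger charge. The same reckoning gives R = 2.77, and the neighbour comes to 2.40, which is less than that. Ring there holds 15.3%, against 21.9% in open dimer and 14.9% in open trimer, and starting material stands at 41.5%.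

The readings were computed with constants of no real substance; scatter was added.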